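Ring B is cut at C3–C4. C4 of the target is a bare benzylic CH2 on C4a of ring A. C2 and C3 carry carbons (C9, C10) that can be esters. C4 can therefore enter as an aryl ester carbonyl and be erased afterwards. The key step is a Dieckmann closure of a trimethyl ester, a 2-(diarylmethyl)succinate whose ring A bears CO2Me at C4a. One operation forms C3–C4, closes ring B and lets C2 settle trans to the single catalytic stereocentre C1. C4 stays masked as a dioxolane until C2 has been alkylated. The ring A oxygen pattern is fixed by symmetry and chelation.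

Key step: step 11

Numbering: the tetralin numbering of the target is used for all intermediates (C1 bears the guaiacyl ring, C2/C3 bear C9/C10, C4 is the benzylic carbon on C4a, ring A runs C4a, C5, C6, C7, C8, C8a).

Assumption: for a linear E-configured acceptor the (S,S) antipode of the diene ligand is taken to expose the Si face of C1, as the usual quadrant model predicts, and both antipodes are available, so the sense of induction is a matter of ligand choice; C2 arises without control in step 8, so the succinates are drawn as the epimer with the C2 configuration of the target and the other epimer is carried along, since step 11 merges them.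

Step 1
Reactants: 1 methyl 3,5-dihydroxy-4-methoxybenzoate
Product: 2 methyl 2-formyl-3,5-dihydroxy-4-methoxybenzoate
Conditions: POCl3, DMF, MeCN, 0 to 40 °C; then ice/H2O
Reagents that add atoms: N,N-dimethylformamide CN(C)C=O (formyl carbon); water O (carbonyl oxygen)
Why: Vilsmeier–Haack formylation; the two free ring positions of 1 are related by symmetry and each lies ortho to one hydroxyl and para to the other, so only one monoaldehyde can form, and the new formyl group deactivates the ring toward a second attack.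

Step 2
Reactants: 2 methyl 2-formyl-3,5-dihydroxy-4-methoxybenzoate
Product: 3 methyl 5-(benzyloxy)-2-formyl-3-hydroxy-4-methoxybenzoate
Conditions: BnBr (1.0 equiv), KHCO3, DMF, 40 °C
Reagents that add atoms: benzyl bromide BrCc1ccccc1
Why: Williamson etherification under mild base; the hydroxyl para to the formyl group is the more acidic and is free, whereas the ortho hydroxyl is held in a hydrogen bond to the aldehyde (the bias that makes 2,4-dihydroxybenzaldehyde alkylate at O4), so benzyl ends up on the future C7 oxygen.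

Step 3
Reactants: 3 methyl 5-(benzyloxy)-2-formyl-3-hydroxy-4-methoxybenzoate
Product: 4 methyl 5-(benzyloxy)-2-formyl-3,4-dimethoxybenzoate
Conditions: MeI, K2CO3, DMF, 40 °C
Reagents that add atoms: iodomethane CI
Why: Williamson methylation with excess MeI and the stronger base overcomes the hydrogen bond and caps the future C5 oxygen, which completes the C5-OMe, C6-OMe, C7-OBn pattern without any regiochemical ambiguity.

Step 4
Reactants: 4 methyl 5-(benzyloxy)-2-formyl-3,4-dimethoxybenzoate
Product: 5 methyl 5-(benzyloxy)-2-(1,3-dioxolan-2-yl)-3,4-dimethoxybenzoate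
Conditions: (Me3SiOCH2)2, Me3SiOTf (cat.), CH2Cl2, −78 to −20 °C; pyridine quench
Reagents that add atoms: 1,2-bis(trimethylsilyloxy)ethane C[Si](C)(C)OCCO[Si](C)(C)C
Why: Noyori acetalisation under aprotic conditions masks the future C4 carbon without passing through a free hemiacetal that could lactonise onto the neighbouring ester, and the dioxolane then keeps C4 inert to hydride, ylide, aryl-rhodium species and enolate.

Step 5
Reactants: 5 methyl 5-(benzyloxy)-2-(1,3-dioxolan-2-yl)-3,4-dimethoxybenzoate
Product: 6 [5-(benzyloxy)-2-(1,3-dioxolan-2-yl)-3,4-dimethoxyphenyl]methanol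
Conditions: LiAlH4, THF, 0 °C; H2O/NaOH work-up
Reagents that add atoms: none
Why: Hydride reduction of the ester with LiAlH4 leaves the dioxolane and the benzyl ether untouched, and the basic work-up avoids acid-induced exchange between the new alcohol and the acetal.

Step 6
Reactants: 6 [5-(benzyloxy)-2-(1,3-dioxolan-2-yl)-3,4-dimethoxyphenyl]methanol; 7 methyl (triphenylphosphoranylidene)acetate
Product: 9 methyl (E)-3-[5-(benzyloxy)-2-(1,3-dioxolan-2-yl)-3,4-dimethoxyphenyl]prop-2-enoate, via dioxolanyl benzaldehyde 8 (not isolated)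
Conditions: MnO2 (excess), CH2Cl2, rt to reflux
Reagents that add atoms: none
Why: Tandem oxidation–Wittig olefination; MnO2 oxidises only the benzylic alcohol, the aldehyde is trapped as it forms by the stabilised ylide with its usual E preference, the neutral medium spares the acetal, and any Z isomer is removed by chromatography.

Step 7
Reactants: 9 methyl (E)-3-[5-(benzyloxy)-2-(1,3-dioxolan-2-yl)-3,4-dimethoxyphenyl]prop-2-enoate; 10 (4-benzyloxy-3-methoxyphenyl)boronic acid
Product: 11 methyl (3R)-3-[4-(benzyloxy)-3-methoxyphenyl]-3-[5-(benzyloxy)-2-(1,3-dioxolan-2-yl)-3,4-dimethoxyphenyl]propanoate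
Conditions: [RhCl(C2H4)2]2 (2.5 mol %), (1S,4S)-2,5-diphenylbicyclo[2.2.2]octa-2,5-diene (5.5 mol %), KOH (0.3 equiv), dioxane/H2O 10:1, 40 °C
Reagents that add atoms: none
Why: Hayashi–Miyaura asymmetric 1,4-addition; the aryl-rhodium species held by the C2-symmetric diene inserts the E-cinnamate at the Si face of C1 and water protonates the rhodium enolate, which sets C1 as R, and the ethylene complex is chosen because its olefins are displaced completely by the chiral diene, whereas a cyclooctadiene complex would stay intact and run a racemic background reaction.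

Step 8
Reactants: 11 methyl (3R)-3-[4-(benzyloxy)-3-methoxyphenyl]-3-[5-(benzyloxy)-2-(1,3-dioxolan-2-yl)-3,4-dimethoxyphenyl]propanoate; 12 methyl bromoacetate
Product: 14 dimethyl (2R)-2-{(R)-[4-(benzyloxy)-3-methoxyphenyl][5-(benzyloxy)-2-formyl-3,4-dimethoxyphenyl]methyl}butanedioate, via dioxolane succinate 13 (not isolated)
Conditions: LiN(i-Pr)2, THF, −78 °C; 12, −78 to −30 °C; then 1 M HCl, THF, rt
Reagents that add atoms: water O (aldehyde oxygen)
Why: Ester enolate alkylation (SN2 on the bromoacetate) followed by acetal hydrolysis; because C4 is still an acetal, the C2 enolate has no acyl group within reach, so the five-membered Claisen closure to an enolisable indanone that an aryl ester at C4a would invite at this stage cannot occur, C2 forms as epimers that converge later, and the electron-rich aryl dioxolane falls to dilute acid while the methyl esters survive.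

Step 9
Reactants: 14 dimethyl (2R)-2-{(R)-[4-(benzyloxy)-3-methoxyphenyl][5-(benzyloxy)-2-formyl-3,4-dimethoxyphenyl]methyl}butanedioate
Product: 15 4-(benzyloxy)-6-{(1R,2R)-1-[4-(benzyloxy)-3-methoxyphenyl]-4-methoxy-2-(methoxycarbonyl)-4-oxobutyl}-2,3-dimethoxybenzoic acid
Conditions: NaClO2, NaH2PO4, 2-methyl-2-butene, t-BuOH/THF/H2O, rt
Reagents that add atoms: sodium chlorite [Na+].[O-]Cl=O
Why: Pinnick oxidation converts the hindered, non-enolisable aryl aldehyde into the acid under weakly acidic conditions that cannot trigger aldol or Claisen chemistry of the succinate, and the alkene scavenger intercepts HOCl before it can chlorinate the electron-rich rings.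

Step 10
Reactants: 15 4-(benzyloxy)-6-{(1R,2R)-1-[4-(benzyloxy)-3-methoxyphenyl]-4-methoxy-2-(methoxycarbonyl)-4-oxobutyl}-2,3-dimethoxybenzoic acid
Product: 16 dimethyl (2R)-2-{(R)-[4-(benzyloxy)-3-methoxyphenyl][5-(benzyloxy)-3,4-dimethoxy-2-(methoxycarbonyl)phenyl]methyl}butanedioate
Conditions: MeI, K2CO3, DMF, rt
Reagents that add atoms: iodomethane CI
Why: Carboxylate O-alkylation (SN2 at MeI) esterifies the doubly ortho-flanked acid without any addition to its hindered carbonyl, and K2CO3 is too weak a base to start a Claisen reaction.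

Step 11
Reactants: 16 dimethyl (2R)-2-{(R)-[4-(benzyloxy)-3-methoxyphenyl][5-(benzyloxy)-3,4-dimethoxy-2-(methoxycarbonyl)phenyl]methyl}butanedioate
Product: 18 dimethyl (1R,2S,3R)-7-(benzyloxy)-1-[4-(benzyloxy)-3-methoxyphenyl]-5,6-dimethoxy-4-oxo-1,2,3,4-tetrahydronaphthalene-2,3-dicarboxylate, via sodium enolate 17 (not isolated)
Conditions: NaOMe (3 equiv), THF/MeOH 10:1, 65 °C, argon; then 1 M HCl, 0 °C
Reagents that add atoms: none
Why: Methoxide reversibly generates the ester enolates of 16, the C3 enolate adds to the C4 aryl ester carbonyl and the tetrahedral intermediate expels methoxide, which is a Dieckmann (intramolecular Claisen) condensation of the kind long used for 1-tetralone-2-carboxylates and, on 2-alkoxy-6-alkylbenzoates, in Staunton–Weinreb annulations. Ring B closes in the 6-(enolexo)-exo-trig mode. The selectivity needed is six- against five-membered closure: attack by the C2 enolate would give an indanone with a quaternary C2 that cannot be deprotonated and is reopened by methoxide, whereas the tetralone keeps an acidic C3–H and is withdrawn as sodium enolate 17, which pulls the whole equilibrium. C3, the new stereocentre, is created when 17 is protonated and stays enolisable, so it settles trans to the C2 ester, while C2 epimerises through its own ester enolate and settles trans to the C1 aryl group, so both C2 epimers of 16 converge on the all-equatorial half-chair dictated by C1. C1 has no acidifying neighbour while the ketone is tied up as its enolate and keeps its configuration. Exclusion of air prevents dehydrogenation of the enolate to a naphthol.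

Step 12
Reactants: 18 dimethyl (1R,2S,3R)-7-(benzyloxy)-1-[4-(benzyloxy)-3-methoxyphenyl]-5,6-dimethoxy-4-oxo-1,2,3,4-tetrahydronaphthalene-2,3-dicarboxylate
Product: 19 dimethyl (1R)-7-hydroxy-1-(4-hydroxy-3-methoxyphenyl)-5,6-dimethoxy-1,2,3,4-tetrahydronaphthalene-2,3-dicarboxylate (C1 fixed; C2/C3 not necessarily uniform)
Conditions: H2 (4 atm), 10% Pd/C, AcOH, HClO4 (cat.), 40 °C
Reagents that add atoms: none
Why: Catalytic hydrogenolysis; the aryl ketone, activated by the para and ortho oxygens of ring A, is reduced to the carbinol and then to CH2 by acid-assisted C–O cleavage as known for 1-tetralone-2-carboxylates, both benzyl ethers fall in the same operation, C1 carries no bond that palladium can cleave, and any loss of uniformity at C3 through the enol or a transient 3,4-alkene is repaired in step 13.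

Step 13
Reactants: 19 dimethyl (1R)-7-hydroxy-1-(4-hydroxy-3-methoxyphenyl)-5,6-dimethoxy-1,2,3,4-tetrahydronaphthalene-2,3-dicarboxylate
Product: 20 dimethyl (1R,2S,3S)-7-hydroxy-1-(4-hydroxy-3-methoxyphenyl)-5,6-dimethoxy-1,2,3,4-tetrahydronaphthalene-2,3-dicarboxylate
Conditions: NaOMe (5 equiv), MeOH, reflux, argon; then 1 M HCl
Reagents that add atoms: none
Why: Base-mediated epimerisation under thermodynamic control; C2 and C3 are each alpha to an ester and equilibrate through their enolates to the isomer with aryl, C9 and C10 all equatorial (1,2-trans and 2,3-trans), C1 is not acidic and serves as the fixed reference, and two equivalents of base are spent on the phenols.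

Step 14
Reactants: 20 dimethyl (1R,2S,3S)-7-hydroxy-1-(4-hydroxy-3-methoxyphenyl)-5,6-dimethoxy-1,2,3,4-tetrahydronaphthalene-2,3-dicarboxylate
Product: 21 (1R,2S,3S)-1-(4-hydroxy-3-methoxyphenyl)-2,3-bis(hydroxymethyl)-5,6-dimethoxy-1,2,3,4-tetrahydronaphthalen-7-ol (target, CNP0197710.1)
Conditions: LiAlH4 (excess), THF, 0 °C to reflux; then 1 M HCl
Reagents that add atoms: none
Why: LiAlH4 reduction of both esters to primary alcohols, with extra hydride to cover the two phenols, touches no stereocentre and follows the known reductions of phenolic lignan esters and lactones to their diols.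

Compound list
1 | methyl 3,5-dihydroxy-4-methoxybenzoate | COC(=O)c1cc(O)c(OC)c(O)c1 | starting material
2 | methyl 2-formyl-3,5-dihydroxy-4-methoxybenzoate | COC(=O)c1cc(O)c(OC)c(O)c1C=O | intermediate
3 | methyl 5-(benzyloxy)-2-formyl-3-hydroxy-4-methoxybenzoate | COC(=O)c1cc(OCc2ccccc2)c(OC)c(O)c1C=O | intermediate
4 | methyl 5-(benzyloxy)-2-formyl-3,4-dimethoxybenzoate | COC(=O)c1cc(OCc2ccccc2)c(OC)c(OC)c1C=O | intermediate
5 | methyl 5-(benzyloxy)-2-(1,3-dioxolan-2-yl)-3,4-dimethoxybenzoate | COC(=O)c1cc(OCc2ccccc2)c(OC)c(OC)c1C1OCCO1 | intermediate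
6 | [5-(benzyloxy)-2-(1,3-dioxolan-2-yl)-3,4-dimethoxyphenyl]methanol | OCc1cc(OCc2ccccc2)c(OC)c(OC)c1C1OCCO1 | intermediate
7 | methyl (triphenylphosphoranylidene)acetate | COC(=O)C=P(c1ccccc1)(c1ccccc1)c1ccccc1 | starting material
8 | 5-(benzyloxy)-2-(1,3-dioxolan-2-yl)-3,4-dimethoxybenzaldehyde (not isolated) | O=Cc1cc(OCc2ccccc2)c(OC)c(OC)c1C1OCCO1 | intermediate
9 | methyl (E)-3-[5-(benzyloxy)-2-(1,3-dioxolan-2-yl)-3,4-dimethoxyphenyl]prop-2-enoate | COC(=O)/C=C/c1cc(OCc2ccccc2)c(OC)c(OC)c1C1OCCO1 | intermediate
10 | (4-benzyloxy-3-methoxyphenyl)boronic acid | COc1cc(B(O)O)ccc1OCc1ccccc1 | starting material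
11 | methyl (3R)-3-[4-(benzyloxy)-3-methoxyphenyl]-3-[5-(benzyloxy)-2-(1,3-dioxolan-2-yl)-3,4-dimethoxyphenyl]propanoate | COC(=O)C[C@H](c1ccc(OCc2ccccc2)c(OC)c1)c1cc(OCc2ccccc2)c(OC)c(OC)c1C1OCCO1 | intermediate
12 | methyl bromoacetate | COC(=O)CBr | starting material
13 | dimethyl (2R)-2-{(R)-[4-(benzyloxy)-3-methoxyphenyl][5-(benzyloxy)-2-(1,3-dioxolan-2-yl)-3,4-dimethoxyphenyl]methyl}butanedioate (not isolated; drawn epimer, C2 epimer carried along) | COC(=O)C[C@@H](C(=O)OC)[C@H](c1ccc(OCc2ccccc2)c(OC)c1)c1cc(OCc2ccccc2)c(OC)c(OC)c1C1OCCO1 | intermediate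
14 | dimethyl (2R)-2-{(R)-[4-(benzyloxy)-3-methoxyphenyl][5-(benzyloxy)-2-formyl-3,4-dimethoxyphenyl]methyl}butanedioate (drawn epimer, C2 epimer carried along) | COC(=O)C[C@@H](C(=O)OC)[C@H](c1ccc(OCc2ccccc2)c(OC)c1)c1cc(OCc2ccccc2)c(OC)c(OC)c1C=O | intermediate
15 | 4-(benzyloxy)-6-{(1R,2R)-1-[4-(benzyloxy)-3-methoxyphenyl]-4-methoxy-2-(methoxycarbonyl)-4-oxobutyl}-2,3-dimethoxybenzoic acid (drawn epimer, C2 epimer carried along) | COC(=O)C[C@@H](C(=O)OC)[C@H](c1ccc(OCc2ccccc2)c(OC)c1)c1cc(OCc2ccccc2)c(OC)c(OC)c1C(=O)O | intermediate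
16 | dimethyl (2R)-2-{(R)-[4-(benzyloxy)-3-methoxyphenyl][5-(benzyloxy)-3,4-dimethoxy-2-(methoxycarbonyl)phenyl]methyl}butanedioate, the trimethyl ester precursor (drawn epimer, C2 epimer carried along) | COC(=O)C[C@@H](C(=O)OC)[C@H](c1ccc(OCc2ccccc2)c(OC)c1)c1cc(OCc2ccccc2)c(OC)c(OC)c1C(=O)OC | intermediate
17 | sodium enolate of 18, sodium (1R,2S)-1-aryl-2,3-bis(methoxycarbonyl)-1,2-dihydronaphthalen-4-olate (not isolated) | COc1cc([C@@H]2c3cc(OCc4ccccc4)c(OC)c(OC)c3C([O-])=C(C(=O)OC)[C@H]2C(=O)OC)ccc1OCc1ccccc1.[Na+] | intermediate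
18 | dimethyl (1R,2S,3R)-7-(benzyloxy)-1-[4-(benzyloxy)-3-methoxyphenyl]-5,6-dimethoxy-4-oxo-1,2,3,4-tetrahydronaphthalene-2,3-dicarboxylate (keto form, in equilibrium with its enol) | COc1cc([C@@H]2c3cc(OCc4ccccc4)c(OC)c(OC)c3C(=O)[C@H](C(=O)OC)[C@H]2C(=O)OC)ccc1OCc1ccccc1 | intermediate
19 | dimethyl (1R)-7-hydroxy-1-(4-hydroxy-3-methoxyphenyl)-5,6-dimethoxy-1,2,3,4-tetrahydronaphthalene-2,3-dicarboxylate (C1 fixed, C2/C3 not necessarily uniform) | COc1cc([C@@H]2c3cc(O)c(OC)c(OC)c3CC(C(=O)OC)C2C(=O)OC)ccc1O | intermediate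
20 | dimethyl (1R,2S,3S)-7-hydroxy-1-(4-hydroxy-3-methoxyphenyl)-5,6-dimethoxy-1,2,3,4-tetrahydronaphthalene-2,3-dicarboxylate (all-equatorial) | COc1cc([C@@H]2c3cc(O)c(OC)c(OC)c3C[C@H](C(=O)OC)[C@H]2C(=O)OC)ccc1O | intermediate
21 | (1R,2S,3S)-1-(4-hydroxy-3-methoxyphenyl)-2,3-bis(hydroxymethyl)-5,6-dimethoxy-1,2,3,4-tetrahydronaphthalen-7-ol | COc1cc([C@@H]2c3cc(O)c(OC)c(OC)c3C[C@H](CO)[C@H]2CO)ccc1O | target

Total step count: 14.
Longest linear sequence: 14 steps (1 to 21); 7, 10 and 12 are bought and enter directly.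

Steps most likely to fail

Step 11. Attack of the C3 enolate on the doubly ortho-flanked, electron-rich aryl ester may be too slow. Intermolecular condensation or saponification by adventitious water could then overtake ring closure. The fallback forms the same C3–C4 bond at the aldehyde oxidation level and sets out from 14. With LiN(SiMe3)2 in THF at −78 °C, the less hindered C3 enolate should add to the C4 aldehyde in an intramolecular aldol reaction. This gives the 4-hydroxytetralin diester F1 as stereoisomers at C2, C3 and C4, with C1 untouched. Hydrogenolysis of F1 over Pd/C in AcOH with catalytic HClO4 removes the benzylic hydroxyl and both benzyl ethers. The fallback comes back to the route at 19, where step 13 makes C2 and C3 uniform.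

Step 7. Insertion of the ortho-substituted cinnamate into the aryl–rhodium bond may be slow, so protodeboronation of the electron-rich boronic acid could consume the nucleophile. The ortho dioxolane may also erode facial discrimination. The fallback replaces catalyst control by a covalently bound auxiliary and sets out from 9.
- Saponification of 9 (LiOH, THF/H2O, buffered acidification) gives the cinnamic acid F2.
- Coupling with (S)-4-phenyl-1,3-oxazolidin-2-one (DCC, DMAP, CH2Cl2) gives the N-enoyl imide F3.
- The aryl Grignard reagent F4 is made from 1-(benzyloxy)-4-bromo-2-methoxybenzene and Mg in THF. It is added with CuBr·SMe2 at −40 °C to the magnesium-chelated s-cis imide, from the face away from the phenyl group. That face is the Si face of C1, and the addition gives the conjugate adduct F5.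
- Methanolysis (NaOMe, MeOH, 0 °C) releases the auxiliary and comes back to the route at 11.

Step 12. The reduction may stall at the carbinol stage or be held up by the hydrogen-bonded enol form. Acid may also divert the carbinol into lactonisation with the C9 ester. The fallback removes the C4 oxygen as a sulfonate instead and sets out from 18.
- Enolate 17 is regenerated (NaH, THF, 0 °C) and trapped with PhN(SO2CF3)2 as the enol triflate F6.
- Palladium-catalysed formate reduction (Pd(OAc)2, PPh3, HCO2H, Et3N, DMF, 60 °C) gives the 1,2-dihydronaphthalene diester F7.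
- Hydrogenation over Pd/C in neutral EtOAc/MeOH saturates C3=C4 and cleaves both benzyl ethers, coming back to the route at 19.

Further compounds
F1 | step 11 | dimethyl (1R)-7-(benzyloxy)-1-[4-(benzyloxy)-3-methoxyphenyl]-4-hydroxy-5,6-dimethoxy-1,2,3,4-tetrahydronaphthalene-2,3-dicarboxylate (stereoisomers at C2, C3 and C4) | COc1cc([C@@H]2c3cc(OCc4ccccc4)c(OC)c(OC)c3C(O)C(C(=O)OC)C2C(=O)OC)ccc1OCc1ccccc1
F2 | step 7 | (E)-3-[5-(benzyloxy)-2-(1,3-dioxolan-2-yl)-3,4-dimethoxyphenyl]prop-2-enoic acid | OC(=O)/C=C/c1cc(OCc2ccccc2)c(OC)c(OC)c1C1OCCO1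
F3 | step 7 | (4S)-3-{(E)-3-[5-(benzyloxy)-2-(1,3-dioxolan-2-yl)-3,4-dimethoxyphenyl]prop-2-enoyl}-4-phenyl-1,3-oxazolidin-2-one | O=C(/C=C/c1cc(OCc2ccccc2)c(OC)c(OC)c1C1OCCO1)N1[C@@H](c2ccccc2)COC1=O
F4 | step 7 | [4-(benzyloxy)-3-methoxyphenyl]magnesium bromide | COc1cc([Mg]Br)ccc1OCc1ccccc1
F5 | step 7 | (4S)-3-{(3R)-3-[4-(benzyloxy)-3-methoxyphenyl]-3-[5-(benzyloxy)-2-(1,3-dioxolan-2-yl)-3,4-dimethoxyphenyl]propanoyl}-4-phenyl-1,3-oxazolidin-2-one | O=C(C[C@H](c1ccc(OCc2ccccc2)c(OC)c1)c1cc(OCc2ccccc2)c(OC)c(OC)c1C1OCCO1)N1[C@@H](c2ccccc2)COC1=O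
F6 | step 12 | dimethyl (1R,2S)-7-(benzyloxy)-1-[4-(benzyloxy)-3-methoxyphenyl]-5,6-dimethoxy-4-{[(trifluoromethyl)sulfonyl]oxy}-1,2-dihydronaphthalene-2,3-dicarboxylate | COc1cc([C@@H]2c3cc(OCc4ccccc4)c(OC)c(OC)c3C(OS(=O)(=O)C(F)(F)F)=C(C(=O)OC)[C@H]2C(=O)OC)ccc1OCc1ccccc1
F7 | step 12 | dimethyl (1R,2S)-7-(benzyloxy)-1-[4-(benzyloxy)-3-methoxyphenyl]-5,6-dimethoxy-1,2-dihydronaphthalene-2,3-dicarboxylate | COc1cc([C@@H]2c3cc(OCc4ccccc4)c(OC)c(OC)c3C=C(C(=O)OC)[C@H]2C(=O)OC)ccc1OCc1ccccc1
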